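**Retrosynthetic overview** (locants: oxolane O1, C2 = pentyl carbon, C3 = carbinol carbon, C4 = CH2, C5 = carbon bearing the side chain; C1' = ester-bearing carbon)
1. Target 17 ⇐ 16 ⇐ 14 by cleavage of the C3 auxiliary ether and O-acylation at C1'.
2. 14 ⇐ Z-dienol 12 by hydroxyl-directed epoxidation and 5-exo cyclisation (O1–C5 bond; sets C5 and C1'); 12 ⇐ lactol 8 + the ylide from salt 10 (C5=C1' alkene).
3. 8 ⇐ γ-lactone 7 ⇐ cyclobutanone 6 by Baeyer–Villiger insertion of O1 into a temporary C2–C5 bond that is not in the target.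
4. 6 ⇐ pentylketene (from heptanoyl chloride 4) + chiral vinyl ether 3 by [2+2] cycloaddition, which forms C2–C3 and C4–C5 together and sets the cis C2/C3 pair.
5. Enabling feature: O1 is flanked by C2 and C5, and C3 carries oxygen 1,3 to C5, so taking O1 out of the oxolane (C5 at carbonyl level) leaves a 2-pentyl-3-alkoxycyclobutanone, the ketene + enol ether retron. Ring order: cyclobutanone (temporary), γ-lactone (opened again), oxolane last.

Key step: step 2

Assumption: (S)-1-[2,4,6-tri(propan-2-yl)phenyl]ethanol and 10-bromodec-1-ene are taken as commercial, and the sense of induction of the auxiliary is assigned from the s-trans enol ether model (the (R)-alcohol would serve in the same route should the sense prove opposite).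

**Step 1**
Reactants: 1 (1S)-1-[2,4,6-tri(propan-2-yl)phenyl]ethan-1-ol; 2 butyl vinyl ether
Product: 3 2-[(1S)-1-(ethenyloxy)ethyl]-1,3,5-tri(propan-2-yl)benzene
Conditions: Pd(OCOCF3)2 (cat.), 4,7-diphenyl-1,10-phenanthroline (cat.), Et3N (cat.), 2 as solvent, 75 °C
Reagents that add atoms: none
Why: Palladium-catalysed transfer vinylation (transetherification) exchanges the butoxy group of the vinyl ether for the hindered alkoxide without touching the carbinol C–O bond, so the auxiliary stereocentre is carried over unchanged.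

**Step 2**
Reactants: 3 2-[(1S)-1-(ethenyloxy)ethyl]-1,3,5-tri(propan-2-yl)benzene; 4 heptanoyl chloride
Product: 6 (2S,3S)-2-pentyl-3-{(1S)-1-[2,4,6-tri(propan-2-yl)phenyl]ethoxy}cyclobutan-1-one, via pentylketene 5 (not isolated)
Conditions: 4 (3 equiv, slow addition), i-Pr2NEt (3.3 equiv), MeCN, 70 °C; product used promptly in step 3
Reagents that add atoms: none
Why: i-Pr2NEt dehydrochlorinates 4 to pentylketene 5, whose electrophilic central carbon is attacked by the nucleophilic CH2 terminus of enol ether 3 in an asynchronous, formally [π2s+π2a] cycloaddition that forms C4–C5 and C2–C3 in one step. The closest known reaction type is the thermal [2+2] cycloaddition of aldoketenes, made in situ from acid chlorides, to alkyl vinyl ethers giving 2-alkyl-3-alkoxycyclobutanones, together with auxiliary-controlled ketene cycloadditions to enol ethers of 1-arylethanols. The only ring closed is the four-membered carbocycle, closed by the cycloaddition itself, with the temporary C2–C5 bond already present in the ketene. C2 is set relative to C3 by the orthogonal approach of the ketene, in which the pentyl group points away from the enol ether and is rotated onto the alkoxy side as the bonds form, so the kinetic product should be cis. C3 is set by the auxiliary: in the s-trans enol ether with the carbinol C–H in the vinyl plane, the triisopropylphenyl ring covers one face and the ketene adds to the other, which for the (S)-auxiliary should give 3S. The step needs regiocontrol (secured by the oxygen lone pair, which polarises the enol ether so that only its CH2 carbon meets the ketene carbonyl carbon), cycloaddition over ketene dimerisation (slow addition of excess 4 to 3) and survival of the epimerisable cis C2 centre (hindered amine, prompt oxidation), and a minor face isomer is a diastereomer and is removable by chromatography.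

**Step 3**
Reactants: 6 (2S,3S)-2-pentyl-3-{(1S)-1-[2,4,6-tri(propan-2-yl)phenyl]ethoxy}cyclobutan-1-one
Product: 7 (4S,5S)-5-pentyl-4-{(1S)-1-[2,4,6-tri(propan-2-yl)phenyl]ethoxy}oxolan-2-one
Conditions: mCPBA, CH2Cl2, 0 °C (solid NaHCO3 as buffer)
Reagents that add atoms: mCPBA, O=C(OO)c1cccc(Cl)c1
Why: Baeyer–Villiger oxidation of the strained cyclobutanone is fast at 0 °C and the more substituted C2 migrates to oxygen with retention, which inserts O1 into the temporary C2–C5 bond and fixes the cis C2/C3 pair in a non-epimerisable γ-lactone.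

**Step 4**
Reactants: 7 (4S,5S)-5-pentyl-4-{(1S)-1-[2,4,6-tri(propan-2-yl)phenyl]ethoxy}oxolan-2-one
Product: 8 (4S,5S)-5-pentyl-4-{(1S)-1-[2,4,6-tri(propan-2-yl)phenyl]ethoxy}oxolan-2-ol (both anomers)
Conditions: i-Bu2AlH (1.1 equiv), CH2Cl2, −78 °C; aqueous potassium sodium tartrate work-up
Reagents that add atoms: none
Why: Partial reduction of a γ-lactone with i-Bu2AlH at −78 °C stops at the tetrahedral aluminium hemiacetal and gives the lactol, a masked C5 aldehyde, without touching any stereocentre.

**Step 5**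
Reactants: 9 10-bromodec-1-ene
Product: 10 (dec-9-en-1-yl)triphenylphosphonium bromide
Conditions: PPh3, MeCN, reflux
Reagents that add atoms: triphenylphosphine, c1ccc(cc1)P(c1ccccc1)c1ccccc1
Why: SN2 quaternisation of triphenylphosphine by a primary bromide is the standard route to Wittig salts and leaves the remote terminal alkene untouched.

**Step 6**
Reactants: 8 (4S,5S)-5-pentyl-4-{(1S)-1-[2,4,6-tri(propan-2-yl)phenyl]ethoxy}oxolan-2-ol; 10 (dec-9-en-1-yl)triphenylphosphonium bromide
Product: 12 (6S,7S,9Z)-7-{(1S)-1-[2,4,6-tri(propan-2-yl)phenyl]ethoxy}nonadeca-9,18-dien-6-ol, via phosphorus ylide 11 (not isolated)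
Conditions: 10 (3 equiv), NaN(SiMe3)2 (2.9 equiv), THF, 0 °C; then 8, −78 °C to rt
Reagents that add atoms: none
Why: Wittig olefination of the lactol through its open hydroxy aldehyde with a non-stabilised, salt-free ylide (in excess to cover the free hydroxyl) is kinetically Z-selective through the early puckered oxaphosphetane transition state, and β-alkoxy lactols of the 2-deoxy sugar type react this way without elimination.

**Step 7**
Reactants: 12 (6S,7S,9Z)-7-{(1S)-1-[2,4,6-tri(propan-2-yl)phenyl]ethoxy}nonadeca-9,18-dien-6-ol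
Product: 14 (1R)-1-[(2R,4S,5S)-5-pentyl-4-{(1S)-1-[2,4,6-tri(propan-2-yl)phenyl]ethoxy}oxolan-2-yl]dec-9-en-1-ol, via epoxy alcohol 13 (not isolated)
Conditions: VO(acac)2 (cat.), t-BuOOH, CH2Cl2, rt; then AcOH (cat.)
Reagents that add atoms: tert-butyl hydroperoxide, CC(C)(C)OO
Why: Hydroxyl-directed vanadium-catalysed epoxidation of the Z bishomoallylic alcohol delivers oxygen from the vanadate of the C2 hydroxyl to the alkene face that gives epoxide 13, and 5-exo-tet opening at C5 by that hydroxyl with inversion then forms the O1–C5 bond, so the 2,5-trans relationship should come from the directed face selection and the threo C5/C1' relationship from the Z geometry plus anti opening, while the remote terminal alkene is not epoxidised.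

**Step 8**
Reactants: 14 (1R)-1-[(2R,4S,5S)-5-pentyl-4-{(1S)-1-[2,4,6-tri(propan-2-yl)phenyl]ethoxy}oxolan-2-yl]dec-9-en-1-ol; 15 hexadecanoyl chloride
Product: 16 (1R)-1-[(2R,4S,5S)-5-pentyl-4-{(1S)-1-[2,4,6-tri(propan-2-yl)phenyl]ethoxy}oxolan-2-yl]dec-9-en-1-yl hexadecanoate
Conditions: 15, pyridine, DMAP (cat.), CH2Cl2, 0 °C to rt
Reagents that add atoms: none
Why: Acylation of the only free hydroxyl (C1') by the acid chloride under nucleophilic catalysis gives the palmitate with retention at C1', the C3 oxygen being blocked by the auxiliary ether.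

**Step 9**
Reactants: 16 (1R)-1-[(2R,4S,5S)-5-pentyl-4-{(1S)-1-[2,4,6-tri(propan-2-yl)phenyl]ethoxy}oxolan-2-yl]dec-9-en-1-yl hexadecanoate
Product: 17 (1R)-1-[(2R,4S,5S)-4-hydroxy-5-pentyloxolan-2-yl]dec-9-en-1-yl hexadecanoate
Conditions: CF3CO2H, CH2Cl2, 0 °C
Reagents that add atoms: none
Why: Acidolysis of the hindered secondary benzylic ether (E1 loss of the auxiliary as its styrene through the 1-arylethyl cation) frees the C3 hydroxyl with its C–O bond intact, while the palmitate, the oxolane and the unactivated terminal alkene should be stable to cold dilute acid.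

**Compound list**
1 | (1S)-1-[2,4,6-tri(propan-2-yl)phenyl]ethan-1-ol | C[C@H](O)c1c(C(C)C)cc(C(C)C)cc1C(C)C | starting material
2 | butyl vinyl ether | C=COCCCC | starting material
3 | 2-[(1S)-1-(ethenyloxy)ethyl]-1,3,5-tri(propan-2-yl)benzene | C=CO[C@@H](C)c1c(C(C)C)cc(C(C)C)cc1C(C)C | intermediate
4 | heptanoyl chloride | CCCCCCC(=O)Cl | starting material
5 | pentylketene (hept-1-en-1-one) | CCCCCC=C=O | intermediate
6 | (2S,3S)-2-pentyl-3-{(1S)-1-[2,4,6-tri(propan-2-yl)phenyl]ethoxy}cyclobutan-1-one | O=C1C[C@H](O[C@@H](C)c2c(C(C)C)cc(C(C)C)cc2C(C)C)[C@@H]1CCCCC | intermediate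
7 | (4S,5S)-5-pentyl-4-{(1S)-1-[2,4,6-tri(propan-2-yl)phenyl]ethoxy}oxolan-2-one | O=C1C[C@H](O[C@@H](C)c2c(C(C)C)cc(C(C)C)cc2C(C)C)[C@H](CCCCC)O1 | intermediate
8 | (4S,5S)-5-pentyl-4-{(1S)-1-[2,4,6-tri(propan-2-yl)phenyl]ethoxy}oxolan-2-ol (both anomers) | OC1C[C@H](O[C@@H](C)c2c(C(C)C)cc(C(C)C)cc2C(C)C)[C@H](CCCCC)O1 | intermediate
9 | 10-bromodec-1-ene | C=CCCCCCCCCBr | starting material
10 | (dec-9-en-1-yl)triphenylphosphonium bromide | C=CCCCCCCCC[P+](c1ccccc1)(c1ccccc1)c1ccccc1.[Br-] | intermediate
11 | (dec-9-en-1-ylidene)triphenylphosphorane | C=CCCCCCCCC=P(c1ccccc1)(c1ccccc1)c1ccccc1 | intermediate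
12 | (6S,7S,9Z)-7-{(1S)-1-[2,4,6-tri(propan-2-yl)phenyl]ethoxy}nonadeca-9,18-dien-6-ol | C=CCCCCCCC/C=C\C[C@H](O[C@@H](C)c1c(C(C)C)cc(C(C)C)cc1C(C)C)[C@H](CCCCC)O | intermediate
13 | (6S,7S,9S,10R)-9,10-epoxy-7-{(1S)-1-[2,4,6-tri(propan-2-yl)phenyl]ethoxy}nonadec-18-en-6-ol | C=CCCCCCCC[C@H]1O[C@H]1C[C@H](O[C@@H](C)c2c(C(C)C)cc(C(C)C)cc2C(C)C)[C@H](CCCCC)O | intermediate
14 | (1R)-1-[(2R,4S,5S)-5-pentyl-4-{(1S)-1-[2,4,6-tri(propan-2-yl)phenyl]ethoxy}oxolan-2-yl]dec-9-en-1-ol | C=CCCCCCCC[C@@H](O)[C@H]1C[C@H](O[C@@H](C)c2c(C(C)C)cc(C(C)C)cc2C(C)C)[C@H](CCCCC)O1 | intermediate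
15 | hexadecanoyl chloride | CCCCCCCCCCCCCCCC(=O)Cl | starting material
16 | (1R)-1-[(2R,4S,5S)-5-pentyl-4-{(1S)-1-[2,4,6-tri(propan-2-yl)phenyl]ethoxy}oxolan-2-yl]dec-9-en-1-yl hexadecanoate | C=CCCCCCCC[C@@H](OC(=O)CCCCCCCCCCCCCCC)[C@H]1C[C@H](O[C@@H](C)c2c(C(C)C)cc(C(C)C)cc2C(C)C)[C@H](CCCCC)O1 | intermediate
17 | (1R)-1-[(2R,4S,5S)-4-hydroxy-5-pentyloxolan-2-yl]dec-9-en-1-yl hexadecanoate | C=CCCCCCCC[C@@H](OC(=O)CCCCCCCCCCCCCCC)[C@H]1C[C@H](O)[C@H](CCCCC)O1 | target

**Totals**
Total step count: 9. Longest linear sequence: 8 steps (steps 1, 2, 3, 4, 6, 7, 8 and 9).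

**Steps most likely to fail**

Step 2. What may go wrong: loss of the ketene to amine-catalysed dimerisation and amine-mediated epimerisation of the kinetic cis centre at C2, with incomplete facial control by the auxiliary as a further loss of material. Fallback (sets out from 3, comes back at 6): the same ketene is generated without base by a Wolff rearrangement. Commercial hexanoyl chloride is treated with Me3SiCHN2 to give 1-diazoheptan-2-one F1. Irradiation of F1 with a near-UV LED (365 nm) in toluene at rt in the presence of 3 gives pentylketene 5, which adds to 3 under neutral conditions to give 6. In either variant a minor face isomer is removed as a diastereomer at the stage of 6 or 7.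

Step 7. What may go wrong: poor facial selectivity in the directed oxygen transfer, because the bulky ether next to the directing hydroxyl may distort the vanadate transition state, leading to cis/trans oxolane mixtures. Fallback (sets out from 12, comes back at 14): the alkene geometry is inverted and a syn-oxidative cyclisation is used instead of the anti epoxide opening. Thiyl-radical isomerisation of 12 (PhSSPh cat., hν, then separation on AgNO3-doped silica) gives the E-dienol F2. Re2O7 with 2,6-lutidine in CH2Cl2 then adds O1 and the C1' hydroxyl to the same face of the E-alkene, which should give the 2,5-trans, threo oxolane 14 directly; the hindered auxiliary ether is a poor ligand for rhenium, so the steric (trans) pathway is expected.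

Step 9. What may go wrong: capture of the benzylic cation by the terminal alkene, addition of the acid across that alkene, or sluggish ionisation of the hindered ether. Fallback (sets out from 7, comes back at 17): the auxiliary is removed before any alkene is present and replaced by an oxidatively cleavable ether. CF3CO2H in CH2Cl2 converts 7 into the hydroxy lactone F3. 4-Methoxybenzyl trichloroacetimidate with catalytic camphorsulfonic acid gives the PMB lactone F4. i-Bu2AlH at −78 °C gives the PMB lactol F5. Wittig reaction with ylide 11 gives the PMB Z-dienol F6. VO(acac)2/t-BuOOH gives the PMB oxolane alcohol F8 through the PMB epoxy alcohol F7. Acylation with 15 gives the PMB palmitate F9, and DDQ in wet buffered CH2Cl2 removes the PMB group to give 17.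

Further compounds
F1 | step 2 | 1-diazoheptan-2-one | CCCCCC(=O)C=[N+]=[N-]
F2 | step 7 | (6S,7S,9E)-7-{(1S)-1-[2,4,6-tri(propan-2-yl)phenyl]ethoxy}nonadeca-9,18-dien-6-ol | C=CCCCCCCC/C=C/C[C@H](O[C@@H](C)c1c(C(C)C)cc(C(C)C)cc1C(C)C)[C@H](CCCCC)O
F3 | step 9 | (4S,5S)-4-hydroxy-5-pentyloxolan-2-one | O=C1C[C@H](O)[C@H](CCCCC)O1
F4 | step 9 | (4S,5S)-4-[(4-methoxyphenyl)methoxy]-5-pentyloxolan-2-one | O=C1C[C@H](OCc2ccc(OC)cc2)[C@H](CCCCC)O1
F5 | step 9 | (4S,5S)-4-[(4-methoxyphenyl)methoxy]-5-pentyloxolan-2-ol | OC1C[C@H](OCc2ccc(OC)cc2)[C@H](CCCCC)O1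
F6 | step 9 | (6S,7S,9Z)-7-[(4-methoxyphenyl)methoxy]nonadeca-9,18-dien-6-ol | C=CCCCCCCC/C=C\C[C@H](OCc1ccc(OC)cc1)[C@H](CCCCC)O
F7 | step 9 | (6S,7S,9S,10R)-9,10-epoxy-7-[(4-methoxyphenyl)methoxy]nonadec-18-en-6-ol | C=CCCCCCCC[C@H]1O[C@H]1C[C@H](OCc2ccc(OC)cc2)[C@H](CCCCC)O
F8 | step 9 | (1R)-1-{(2R,4S,5S)-4-[(4-methoxyphenyl)methoxy]-5-pentyloxolan-2-yl}dec-9-en-1-ol | C=CCCCCCCC[C@@H](O)[C@H]1C[C@H](OCc2ccc(OC)cc2)[C@H](CCCCC)O1
F9 | step 9 | (1R)-1-{(2R,4S,5S)-4-[(4-methoxyphenyl)methoxy]-5-pentyloxolan-2-yl}dec-9-en-1-yl hexadecanoate | C=CCCCCCCC[C@@H](OC(=O)CCCCCCCCCCCCCCC)[C@H]1C[C@H](OCc2ccc(OC)cc2)[C@H](CCCCC)O1
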